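## Retrosynthetic overview

1. Structural feature used: indane carbon C1, which carries the ketone carbon C8 with ring D, lies between ring-A carbon C7a and C2 (ring C, next to C3 with ring B). C1 can therefore be slipped as one carbene carbon into a strained C7a–C2 bond (ring A = fused benzene ring, oxygens at C4 and C6).
2. Endgame: target ⇐ hexamethyl ether (ether cleavage) ⇐ C1=C2 enone (hydrogenation anti to ring B sets C1 and C2) ⇐ 1-aroyl-2-hydroxy-2,3-diarylindane (dehydration).
3. Key disconnection: C1–C7a and C1–C2 ⇒ a 7,8-diarylbenzocyclobutenol holding rings A, B and C, plus 2-diazo-1-(4-methoxyphenyl)ethanone (C1, C8, ring D), united by rhodium-catalysed C–C cleavage, carbene insertion and aldol closure.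
4. Benzocyclobutenol ⇐ photocyclisation of a 2-benzylbenzophenone (forms C2–C3) ⇐ Negishi benzylation of a 2-bromobenzophenone ⇐ aryl Grignard addition and oxidation; chiral chromatography fixes C3 before the key step.
5. Ring order: the four benzene rings are bought, the four-membered ring is made first (step 4) and is then expanded into the five-membered indane ring (step 7).

Key step: step 7

Assumption: the photocyclisation of step 4 is taken to give the benzocyclobutenol epimer with the hydroxyl trans to ring B (conrotatory closure of the dienol with hydroxyl and ring B both outside); this carbinol centre is lost in step 7, so its configuration has no consequence.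
Assumption: the enantiomer from step 6 with the R configuration at C8 is identified by X-ray anomalous dispersion or vibrational circular dichroism before it is carried on.

## Route

Step 1
Reactants: 1 1-bromo-3,5-dimethoxybenzene; 2 2-bromo-3,5-dimethoxybenzaldehyde
Product: 4 racemic (2-bromo-3,5-dimethoxyphenyl)(3,5-dimethoxyphenyl)methanol, via 3,5-dimethoxyphenylmagnesium bromide 3 (not isolated)
Conditions: Mg, THF, 40 °C (from 1); then 2, THF, 0 °C; aq. NH4Cl
Reagents that add atoms: none
Why: Grignard addition of the aryl nucleophile to the aldehyde is fast at 0 °C and leaves the hindered aryl bromide untouched; the carbinol centre is formed as a racemate and is removed in step 2.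

Step 2
Reactants: 4 racemic (2-bromo-3,5-dimethoxyphenyl)(3,5-dimethoxyphenyl)methanol
Product: 5 (2-bromo-3,5-dimethoxyphenyl)(3,5-dimethoxyphenyl)methanone
Conditions: Dess–Martin periodinane, CH2Cl2, 20 °C
Reagents that add atoms: none
Why: Dess–Martin oxidation of a diaryl carbinol to the benzophenone is mild, neutral and tolerates the aryl bromide and the methyl ethers.

Step 3
Reactants: 5 (2-bromo-3,5-dimethoxyphenyl)(3,5-dimethoxyphenyl)methanone; 6 4-methoxybenzyl chloride
Product: 8 [3,5-dimethoxy-2-(4-methoxybenzyl)phenyl](3,5-dimethoxyphenyl)methanone, via (4-methoxybenzyl)zinc chloride 7 (not isolated)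
Conditions: Zn dust, LiCl, THF, 25 °C (from 6); then 5, Pd(OAc)2 (2 mol%), SPhos (4 mol%), THF, 25 → 50 °C
Reagents that add atoms: none
Why: Negishi coupling, in which zerovalent palladium inserts into the C–Br bond activated by the ortho aroyl group and the benzylzinc chloride transfers the benzyl group; the diaryl ketone is inert to the organozinc, which is why the benzyl group is introduced after the oxidation and not on the aldehyde.

Step 4
Reactants: 8 [3,5-dimethoxy-2-(4-methoxybenzyl)phenyl](3,5-dimethoxyphenyl)methanone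
Product: 10 rac-(7R,8R)-7-(3,5-dimethoxyphenyl)-2,4-dimethoxy-8-(4-methoxyphenyl)bicyclo[4.2.0]octa-1,3,5-trien-7-ol, via E-xylylenol photoenol 9 (not isolated)
Conditions: hν (350 nm), degassed dry benzene (0.01 M), 15 °C; evaporation below 25 °C
Reagents that add atoms: none
Why: Norrish–Yang photocyclisation of an o-benzylbenzophenone, in which the excited ketone takes a hydrogen from the doubly benzylic CH2 (1,5-transfer) to give dienol 9 and thermal conrotatory 4π closure of 9 forms the C7–C8 bond; with hydroxyl and ring B both outside in 9 the hydroxyl should end up trans to ring B, and the two new centres are formed as a racemate.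

Step 5
Reactants: 11 4-methoxybenzoyl chloride
Product: 12 2-diazo-1-(4-methoxyphenyl)ethanone
Conditions: TMSCHN2 (2 equiv), THF/MeCN 1:1, 0 → 20 °C
Reagents that add atoms: (trimethylsilyl)diazomethane, C[Si](C)(C)C=[N+]=[N-]
Why: Arndt–Eistert-type acylation of the diazo carbon by the aroyl chloride, followed by loss of the silyl group to chloride, gives the α-diazoketone; without silver or light no Wolff rearrangement follows.

Step 6
Reactants: 10 rac-(7R,8R)-7-(3,5-dimethoxyphenyl)-2,4-dimethoxy-8-(4-methoxyphenyl)bicyclo[4.2.0]octa-1,3,5-trien-7-ol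
Product: 13 (7R,8R)-7-(3,5-dimethoxyphenyl)-2,4-dimethoxy-8-(4-methoxyphenyl)bicyclo[4.2.0]octa-1,3,5-trien-7-ol
Conditions: preparative chiral SFC (amylose tris(3,5-dimethylphenylcarbamate) phase, CO2/i-PrOH), 15 °C; fractions evaporated cold, stored at −20 °C
Reagents that add atoms: none
Why: Chromatographic resolution on a polysaccharide carbamate phase should separate the enantiomers of this triaryl tertiary alcohol and secures C8 (the later C3) as R; the material is kept cold because reversible ring opening to achiral dienol 9 would racemise it.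

Step 7
Reactants: 13 (7R,8R)-7-(3,5-dimethoxyphenyl)-2,4-dimethoxy-8-(4-methoxyphenyl)bicyclo[4.2.0]octa-1,3,5-trien-7-ol; 12 2-diazo-1-(4-methoxyphenyl)ethanone
Product: 14 [(1S,2R,3R)-2-(3,5-dimethoxyphenyl)-2-hydroxy-4,6-dimethoxy-3-(4-methoxyphenyl)-2,3-dihydro-1H-inden-1-yl](4-methoxyphenyl)methanone
Conditions: [Rh(OH)(cod)]2 (2.5 mol%), toluene, 0 → 20 °C, 12 (1.5 equiv) added over 1 h
Reagents that add atoms: none
Why: The hydroxide on monovalent rhodium exchanges with the tertiary alcohol of 13, and strain-driven β-carbon elimination of the bond between the carbinol carbon and ring A gives an aryl–rhodium species at the future C7a carrying the ketone C2(=O)–ring C; 12 then loses N2 on rhodium, the aryl group migrates to the carbene carbon (1,1-migratory insertion, C7a–C1), and the rhodium enolate adds to the C2 ketone (C1–C2) before protonolysis by the next molecule of 13 releases 14. The closest known reaction is the [Rh(OH)(cod)]2-catalysed formal insertion of diazo ester carbenes into this same bond of benzocyclobutenols to give 2-indanols, an acceptor diazoketone being the same reagent type. The one new ring, the five-membered ring C1–C2–C3–C3a–C7a, closes by a 5-exo-trig (enolexo) aldol addition. C1 and C2 are set in that aldol step, where a rhodium-bridged closed transition state should place ring C trans to ring B and the aroyl group cis to the hydroxyl, but neither needs control because both are erased in step 8; C3 is carried over from C8 of 13. The step needs cleavage of the aryl–carbinol bond and not the C7–C8 bond, which the stronger aryl–rhodium bond secures, and it needs carbene capture and ring closure to outrun enolisation of the transient α,α-diaryl ketone at C3, which the base-free medium, the low temperature and the intramolecular aldol favour.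

Step 8
Reactants: 14 [(1S,2R,3R)-2-(3,5-dimethoxyphenyl)-2-hydroxy-4,6-dimethoxy-3-(4-methoxyphenyl)-2,3-dihydro-1H-inden-1-yl](4-methoxyphenyl)methanone
Product: 15 [(1S)-2-(3,5-dimethoxyphenyl)-5,7-dimethoxy-1-(4-methoxyphenyl)-1H-inden-3-yl](4-methoxyphenyl)methanone
Conditions: TsOH·H2O (10 mol%), toluene, 40 °C
Reagents that add atoms: none
Why: Acid-catalysed aldol dehydration of the β-hydroxy ketone through the enol of the C8 ketone should give the C1=C2 enone conjugated with ring A and the carbonyl; C1 and C2 lose their configuration and the acidic C3–H is left alone because no base is present.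

Step 9
Reactants: 15 [(1S)-2-(3,5-dimethoxyphenyl)-5,7-dimethoxy-1-(4-methoxyphenyl)-1H-inden-3-yl](4-methoxyphenyl)methanone
Product: 16 [(1R,2R,3R)-2-(3,5-dimethoxyphenyl)-4,6-dimethoxy-3-(4-methoxyphenyl)-2,3-dihydro-1H-inden-1-yl](4-methoxyphenyl)methanone
Conditions: H2 (1–3 atm), 10% Pd/C, EtOAc, 20 °C
Reagents that add atoms: none
Why: Heterogeneous syn-hydrogenation of the tetrasubstituted enone should occur on the face opposite ring B at C3, so both hydrogens arrive cis and C1 (R) and C2 (R) are set with aroyl group, ring C and ring B all on one face.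

Step 10
Reactants: 16 [(1R,2R,3R)-2-(3,5-dimethoxyphenyl)-4,6-dimethoxy-3-(4-methoxyphenyl)-2,3-dihydro-1H-inden-1-yl](4-methoxyphenyl)methanone
Product: 17 [(1R,2R,3R)-2-(3,5-dihydroxyphenyl)-4,6-dihydroxy-3-(4-hydroxyphenyl)-2,3-dihydro-1H-inden-1-yl](4-hydroxyphenyl)methanone
Conditions: BBr3 (12 equiv), CH2Cl2, −78 → 0 °C; then H2O, 0 °C
Reagents that add atoms: none
Why: Lewis-acid cleavage of the six aryl methyl ethers by bromide attack on the boron-bound O-methyl groups; the temperature is held at or below 0 °C so that C1, α to the ketone, is not epimerised and ring C does not attack the boron-bound carbonyl.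

## Compound list

1 | 1-bromo-3,5-dimethoxybenzene | COc1cc(Br)cc(OC)c1 | starting material
2 | 2-bromo-3,5-dimethoxybenzaldehyde | O=Cc1cc(OC)cc(OC)c1Br | starting material
3 | 3,5-dimethoxyphenylmagnesium bromide (formed and used in solution) | COc1cc([Mg]Br)cc(OC)c1 | intermediate
4 | racemic (2-bromo-3,5-dimethoxyphenyl)(3,5-dimethoxyphenyl)methanol | OC(c1cc(OC)cc(OC)c1)c1cc(OC)cc(OC)c1Br | intermediate
5 | (2-bromo-3,5-dimethoxyphenyl)(3,5-dimethoxyphenyl)methanone | O=C(c1cc(OC)cc(OC)c1)c1cc(OC)cc(OC)c1Br | intermediate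
6 | 4-methoxybenzyl chloride | COc1ccc(CCl)cc1 | starting material
7 | (4-methoxybenzyl)zinc chloride (formed and used in solution) | COc1ccc(C[Zn]Cl)cc1 | intermediate
8 | [3,5-dimethoxy-2-(4-methoxybenzyl)phenyl](3,5-dimethoxyphenyl)methanone | O=C(c1cc(OC)cc(OC)c1)c1cc(OC)cc(OC)c1Cc1ccc(OC)cc1 | intermediate
9 | E-xylylenol photoenol, (3,5-dimethoxyphenyl)[3,5-dimethoxy-6-(4-methoxybenzylidene)cyclohexa-2,4-dien-1-ylidene]methanol, hydroxyl and 4-methoxyphenyl both on the outer side (transient) | O/C(c1cc(OC)cc(OC)c1)=C1\C=C(OC)C=C(OC)/C1=C\c1ccc(OC)cc1 | intermediate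
10 | rac-(7R,8R)-7-(3,5-dimethoxyphenyl)-2,4-dimethoxy-8-(4-methoxyphenyl)bicyclo[4.2.0]octa-1,3,5-trien-7-ol (racemate, both enantiomers written; hydroxyl trans to the 4-methoxyphenyl group) | O[C@]1(c2cc(OC)cc(OC)c2)c2cc(OC)cc(OC)c2[C@H]1c1ccc(OC)cc1.O[C@@]1(c2cc(OC)cc(OC)c2)c2cc(OC)cc(OC)c2[C@@H]1c1ccc(OC)cc1 | intermediate
11 | 4-methoxybenzoyl chloride | COc1ccc(C(Cl)=O)cc1 | starting material
12 | 2-diazo-1-(4-methoxyphenyl)ethanone | [N-]=[N+]=CC(=O)c1ccc(OC)cc1 | intermediate
13 | (7R,8R)-7-(3,5-dimethoxyphenyl)-2,4-dimethoxy-8-(4-methoxyphenyl)bicyclo[4.2.0]octa-1,3,5-trien-7-ol | O[C@]1(c2cc(OC)cc(OC)c2)c2cc(OC)cc(OC)c2[C@H]1c1ccc(OC)cc1 | intermediate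
14 | [(1S,2R,3R)-2-(3,5-dimethoxyphenyl)-2-hydroxy-4,6-dimethoxy-3-(4-methoxyphenyl)-2,3-dihydro-1H-inden-1-yl](4-methoxyphenyl)methanone | O=C(c1ccc(OC)cc1)[C@H]1c2cc(OC)cc(OC)c2[C@@H](c2ccc(OC)cc2)[C@]1(O)c1cc(OC)cc(OC)c1 | intermediate
15 | [(1S)-2-(3,5-dimethoxyphenyl)-5,7-dimethoxy-1-(4-methoxyphenyl)-1H-inden-3-yl](4-methoxyphenyl)methanone | O=C(c1ccc(OC)cc1)C1=C(c2cc(OC)cc(OC)c2)[C@H](c2ccc(OC)cc2)c2c(OC)cc(OC)cc12 | intermediate
16 | [(1R,2R,3R)-2-(3,5-dimethoxyphenyl)-4,6-dimethoxy-3-(4-methoxyphenyl)-2,3-dihydro-1H-inden-1-yl](4-methoxyphenyl)methanone (all-cis) | O=C(c1ccc(OC)cc1)[C@H]1c2cc(OC)cc(OC)c2[C@@H](c2ccc(OC)cc2)[C@H]1c1cc(OC)cc(OC)c1 | intermediate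
17 | [(1R,2R,3R)-2-(3,5-dihydroxyphenyl)-4,6-dihydroxy-3-(4-hydroxyphenyl)-2,3-dihydro-1H-inden-1-yl](4-hydroxyphenyl)methanone | O=C(c1ccc(O)cc1)[C@H]1c2cc(O)cc(O)c2[C@@H](c2ccc(O)cc2)[C@H]1c1cc(O)cc(O)c1 | target

## Step count and risks

Total step count: 10 steps.
Longest linear sequence: 9 steps (steps 1, 2, 3, 4, 6, 7, 8, 9, 10; from 1 and 2 to 17). Step 5 is a one-step side branch.

Steps most likely to fail:

**Step 7 (key step).** Several processes can divert it:
- β-carbon elimination on the C7–C8 side, or protonation of the aryl–rhodium bond before the carbene is captured; both give ring-opened ketones, the first returning 8;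
- dimerisation of the acceptor-only carbene;
- protonation of the rhodium enolate before the aldol closure.

Fallback (sets out from 13, returns at 14): the carbene carbon is brought in at the ester oxidation level, for which this insertion is established, and ring D is attached afterwards. Compound 13 and ethyl diazoacetate under the conditions of step 7 should give ethyl (1S,2R,3R)-2-(3,5-dimethoxyphenyl)-2-hydroxy-4,6-dimethoxy-3-(4-methoxyphenyl)-2,3-dihydro-1H-indene-1-carboxylate F1. Aminolysis with MeNH(OMe)·HCl and i-PrMgCl (THF, −20 °C) should give (1S,2R,3R)-2-(3,5-dimethoxyphenyl)-2-hydroxy-N,4,6-trimethoxy-3-(4-methoxyphenyl)-N-methyl-2,3-dihydro-1H-indene-1-carboxamide F2. 4-Methoxyphenylmagnesium bromide (THF, −20 → 0 °C) should then convert F2 into ketone 14.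

**Step 6 (resolution, with what it must carry through steps 7 and 8).** The configuration at C8 can be lost after the resolution: reversible thermal conrotatory opening of 13 to the achiral dienol 9 racemises it during chromatography or storage (the same process would allow the unwanted enantiomer to be recycled by gentle warming). The same centre can erode later by enolisation of the ring-opened ketone in step 7 or by acid-mediated proton shift in indene 15.

Fallback (sets out from 10, returns at 16): the resolution is moved behind the point where all three centres are fixed. Racemate 10 is taken through steps 7 to 9 unchanged, which should give the racemate of 14 F3, the racemate of 15 F4 and the racemate of the all-cis hexamethyl ether F5. F5 has no labile centre under neutral conditions and is resolved by preparative chiral HPLC on the same type of phase to give 16.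

**Step 9 (hydrogenation).** Hydrogen uptake at the hindered tetrasubstituted double bond may be slow, which gives time for hydrogenolysis of the benzylic ketone and for double-bond migration on the metal.

Fallback (sets out from 15, returns at 16): the two hydrogens are delivered in separate polar steps. Conjugate hydride transfer with catalytic [(Ph3P)CuH]6 and PhMe2SiH (toluene, 20 °C) should add hydride to C2 from the face opposite ring B and give the dimethylphenylsilyl enol ether of 16 F6 (C1=C8 enol ether, ring C now cis to ring B). Protonation with AcOH/Bu4NF in THF at −78 °C should then occur at C1 from the face opposite ring C and give all-cis 16.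

## Further compounds

F1 | step 7 | ethyl (1S,2R,3R)-2-(3,5-dimethoxyphenyl)-2-hydroxy-4,6-dimethoxy-3-(4-methoxyphenyl)-2,3-dihydro-1H-indene-1-carboxylate | CCOC(=O)[C@H]1c2cc(OC)cc(OC)c2[C@@H](c2ccc(OC)cc2)[C@]1(O)c1cc(OC)cc(OC)c1
F2 | step 7 | (1S,2R,3R)-2-(3,5-dimethoxyphenyl)-2-hydroxy-N,4,6-trimethoxy-3-(4-methoxyphenyl)-N-methyl-2,3-dihydro-1H-indene-1-carboxamide | CON(C)C(=O)[C@H]1c2cc(OC)cc(OC)c2[C@@H](c2ccc(OC)cc2)[C@]1(O)c1cc(OC)cc(OC)c1
F3 | step 6 | racemate of 14, rac-[(1S,2R,3R)-2-(3,5-dimethoxyphenyl)-2-hydroxy-4,6-dimethoxy-3-(4-methoxyphenyl)-2,3-dihydro-1H-inden-1-yl](4-methoxyphenyl)methanone (both enantiomers written) | O=C(c1ccc(OC)cc1)[C@H]1c2cc(OC)cc(OC)c2[C@@H](c2ccc(OC)cc2)[C@]1(O)c1cc(OC)cc(OC)c1.O=C(c1ccc(OC)cc1)[C@@H]1c2cc(OC)cc(OC)c2[C@H](c2ccc(OC)cc2)[C@@]1(O)c1cc(OC)cc(OC)c1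
F4 | step 6 | racemate of 15, rac-[2-(3,5-dimethoxyphenyl)-5,7-dimethoxy-1-(4-methoxyphenyl)-1H-inden-3-yl](4-methoxyphenyl)methanone (both enantiomers written) | O=C(c1ccc(OC)cc1)C1=C(c2cc(OC)cc(OC)c2)[C@H](c2ccc(OC)cc2)c2c(OC)cc(OC)cc12.O=C(c1ccc(OC)cc1)C1=C(c2cc(OC)cc(OC)c2)[C@@H](c2ccc(OC)cc2)c2c(OC)cc(OC)cc12
F5 | step 6 | racemate of 16, rac-[(1R,2R,3R)-2-(3,5-dimethoxyphenyl)-4,6-dimethoxy-3-(4-methoxyphenyl)-2,3-dihydro-1H-inden-1-yl](4-methoxyphenyl)methanone (both enantiomers written) | O=C(c1ccc(OC)cc1)[C@H]1c2cc(OC)cc(OC)c2[C@@H](c2ccc(OC)cc2)[C@H]1c1cc(OC)cc(OC)c1.O=C(c1ccc(OC)cc1)[C@@H]1c2cc(OC)cc(OC)c2[C@H](c2ccc(OC)cc2)[C@@H]1c1cc(OC)cc(OC)c1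
F6 | step 9 | dimethylphenylsilyl enol ether of 16 (C1=C8 double bond, geometry not defined; C2 and C3 as in 16) | C[Si](C)(c1ccccc1)OC(c1ccc(OC)cc1)=C1c2cc(OC)cc(OC)c2[C@@H](c2ccc(OC)cc2)[C@H]1c1cc(OC)cc(OC)c1
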